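**Assumption:** the SMILES is taken literally, so the aroyl group on the cyclohexene is 3,5-dihydroxy-4-prenylbenzoyl, with no hydroxyl ortho to that ketone. Configuration of the core: C1 (acyl) R, C2 (chalcone aryl) S, C6 (dihydroxyphenyl) S.

## Retrosynthetic overview

1. Target 30 ⇐ octaacetate 29 by one mild methanolysis. All phenols travel as acetates late on, because acid at the end would risk chroman and ketal formation.
2. 29 ⇐ Liebeskind–Srogl acyl coupling of cyclohexene thioester 28 with the prenylated resorcinol boronic acid 25 (aryl ketone C–C bond).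
3. 28 ⇐ acid 27 ⇐ ketol 26 ⇐ endo, copper/bis(oxazoline)-catalysed Diels–Alder of the C20 chalcone-diene 13 with the chelating α'-hydroxy enone 17. This forms the cyclohexene and all three stereocentres.
4. 13 ⇐ Claisen–Schmidt chalcone, then Stille dienylation. 17 ⇐ aldol condensation of the same aldehyde 4 with 3-hydroxy-3-methylbutan-2-one. 25 ⇐ resorcinol by ortho-lithiation/prenylation and meta C–H borylation.
5. Ring order: the four benzene rings come from resorcinol; the cyclohexene is the only ring formed (step 19).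

## Route

Step 1
Reactants: 1 resorcinol
Product: 3 2,4-dihydroxybenzaldehyde, via aryl iminium chloride 2 (not isolated)
Conditions: POCl3, DMF, MeCN, −15 °C → rt; then H2O, 50 °C
Reagents that add atoms: N,N-dimethylformamide CN(C)C=O (formyl carbon); water O (formyl oxygen); phosphoryl chloride O=P(Cl)(Cl)Cl (chloride of 2 only)
Why: Vilsmeier–Haack formylation attacks C4, para to one hydroxyl and ortho to the other, and the iminium salt is hydrolysed to the aldehyde.

Step 2
Reactants: 3 2,4-dihydroxybenzaldehyde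
Product: 4 2,4-bis(methoxymethoxy)benzaldehyde
Conditions: NaH, MOMCl, DMF, 0 °C → rt
Reagents that add atoms: chloromethyl methyl ether COCCl
Why: O-alkylation of both phenoxides (Williamson-type MOM ether formation); NaH is used so that the hydrogen-bonded ortho phenol also reacts.

Step 3
Reactants: 1 resorcinol
Product: 5 1-(2,4-dihydroxyphenyl)ethanone
Conditions: AcOH, ZnCl2, 140 °C
Reagents that add atoms: acetic acid CC(=O)O
Why: Nencki reaction (ZnCl2-mediated Friedel–Crafts C-acylation) at the position ortho/para to the two hydroxyls.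

Step 4
Reactants: 5 1-(2,4-dihydroxyphenyl)ethanone
Product: 6 1-(2,4-dihydroxy-3-iodophenyl)ethanone
Conditions: I2, HIO3, EtOH/H2O, 35 °C
Reagents that add atoms: iodine II; iodic acid OI(=O)=O
Why: Electrophilic aromatic iodination at C3, the carbon flanked by both hydroxyls, as in the aqueous iodination of resorcinol to 2-iodoresorcinol.

Step 5
Reactants: 6 1-(2,4-dihydroxy-3-iodophenyl)ethanone
Product: 7 1-[2-hydroxy-3-iodo-4-(methoxymethoxy)phenyl]ethanone
Conditions: MOMCl (1.2 equiv), K2CO3, acetone, rt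
Reagents that add atoms: chloromethyl methyl ether COCCl
Why: Selective Williamson-type MOM protection of the 4-hydroxyl; the 2-hydroxyl is hydrogen-bonded to the ketone and stays free.

Step 6
Reactants: 7 1-[2-hydroxy-3-iodo-4-(methoxymethoxy)phenyl]ethanone; 4 2,4-bis(methoxymethoxy)benzaldehyde
Product: 8 (E)-1-[2-hydroxy-3-iodo-4-(methoxymethoxy)phenyl]-3-[2,4-bis(methoxymethoxy)phenyl]prop-2-en-1-one
Conditions: KOH, EtOH/H2O, rt
Reagents that add atoms: none
Why: Claisen–Schmidt aldol condensation; E1cB dehydration gives the conjugated E-enone.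

Step 7
Reactants: 8 MOM-protected iodochalcone
Product: 9 (E)-1-(2,4-dihydroxy-3-iodophenyl)-3-(2,4-dihydroxyphenyl)prop-2-en-1-one
Conditions: HCl (3 M aq), MeOH, 45 °C
Reagents that add atoms: none
Why: Acid-catalysed acetal exchange removes the three MOM groups while no acid-sensitive diene or prenyl group is present yet.

Step 8
Reactants: 9 tetrahydroxy iodochalcone
Product: 10 (E)-1-(2,4-diacetoxy-3-iodophenyl)-3-(2,4-diacetoxyphenyl)prop-2-en-1-one
Conditions: Ac2O, pyridine, DMAP (cat.), CH2Cl2, rt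
Reagents that add atoms: acetic anhydride CC(=O)OC(C)=O
Why: DMAP-catalysed O-acylation of all four phenols; acetates are removable without acid at the end and lower the electron density of the later diene.

Step 9
Reactants: 11 2-methylbut-1-en-3-yne
Product: 12 (E)-tributyl(3-methylbuta-1,3-dien-1-yl)stannane
Conditions: Bu3SnH, AIBN (cat.), neat, 85 °C
Reagents that add atoms: tributyltin hydride CCCC[SnH](CCCC)CCCC
Why: Radical hydrostannylation of the terminal alkyne puts tin on the terminal carbon and equilibrates to the E-vinylstannane.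

Step 10
Reactants: 10 tetraacetoxy iodochalcone; 12 dienylstannane
Product: 13 (E)-1-{2,4-diacetoxy-3-[(E)-3-methylbuta-1,3-dien-1-yl]phenyl}-3-(2,4-diacetoxyphenyl)prop-2-en-1-one
Conditions: Pd2(dba)3 (5 mol %), AsPh3 (20 mol %), CuI (10 mol %), DMF, 50 °C
Reagents that add atoms: none
Why: Stille coupling under base-free conditions keeps the aryl acetates and transfers the dienyl group with retention of E geometry.

Step 11
Reactants: 4 2,4-bis(methoxymethoxy)benzaldehyde; 14 3-hydroxy-3-methylbutan-2-one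
Product: 15 (E)-1-[2,4-bis(methoxymethoxy)phenyl]-4-hydroxy-4-methylpent-1-en-3-one
Conditions: LiOH·H2O, MeOH/H2O, rt
Reagents that add atoms: none
Why: Aldol condensation of the only enolisable position (the methyl group) gives the E α'-hydroxy enone, a chelating acrylate equivalent.

Step 12
Reactants: 15 MOM-protected α'-hydroxy enone
Product: 16 (E)-1-(2,4-dihydroxyphenyl)-4-hydroxy-4-methylpent-1-en-3-one
Conditions: HCl (3 M aq), MeOH, rt
Reagents that add atoms: none
Why: Acid-catalysed acetal exchange removes both MOM groups; the E-enone and the tertiary alcohol tolerate dilute acid.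

Step 13
Reactants: 16 dihydroxyphenyl α'-hydroxy enone
Product: 17 (E)-1-(2,4-diacetoxyphenyl)-4-hydroxy-4-methylpent-1-en-3-one
Conditions: Ac2O, pyridine, 0 °C → rt (no DMAP)
Reagents that add atoms: acetic anhydride CC(=O)OC(C)=O
Why: Chemoselective O-acylation of the two phenols; the hindered tertiary alcohol needed for chelation is not acylated without DMAP.

Step 14
Reactants: 1 resorcinol
Product: 18 1,3-bis(methoxymethoxy)benzene
Conditions: NaH, MOMCl, DMF, 0 °C → rt
Reagents that add atoms: chloromethyl methyl ether COCCl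
Why: Williamson-type MOM ether formation installs two ortho-directing groups.

Step 15
Reactants: 18 1,3-bis(methoxymethoxy)benzene; 19 1-bromo-3-methylbut-2-ene (prenyl bromide)
Product: 21 1,3-bis(methoxymethoxy)-2-(3-methylbut-2-en-1-yl)benzene, via aryllithium 20 (not isolated)
Conditions: nBuLi, THF, 0 °C; then CuI (10 mol %), prenyl bromide, −20 °C → rt
Reagents that add atoms: n-butyllithium [Li]CCCC (lithium of 20 only)
Why: Directed ortho-metalation occurs at C2 between the two MOM ethers, and copper-catalysed SN2 allylation gives the linear prenyl arene.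

Step 16
Reactants: 21 prenylated bis-MOM ether
Product: 22 2-(3-methylbut-2-en-1-yl)benzene-1,3-diol
Conditions: HCl (2 M aq), MeOH, rt
Reagents that add atoms: none
Why: Acid-catalysed acetal exchange at room temperature removes the MOM groups faster than the prenyl phenol cyclises to a chroman.

Step 17
Reactants: 22 2-prenylresorcinol
Product: 23 2-(3-methylbut-2-en-1-yl)-1,3-phenylene diacetate
Conditions: Ac2O, pyridine, DMAP (cat.), CH2Cl2, rt
Reagents that add atoms: acetic anhydride CC(=O)OC(C)=O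
Why: O-acylation gives the same base-labile protection as on the other fragments.

Step 18
Reactants: 23 2-prenyl-1,3-phenylene diacetate
Product: 25 [3,5-diacetoxy-4-(3-methylbut-2-en-1-yl)phenyl]boronic acid, via pinacol boronate 24 (not isolated)
Conditions: [Ir(OMe)(cod)]2 (1.5 mol %), dtbpy (3 mol %), B2pin2 (1.0 equiv), THF, 60 °C; then NaIO4, NH4OAc, acetone/H2O, rt
Reagents that add atoms: bis(pinacolato)diboron CC1(C)OB(OC1(C)C)B1OC(C)(C)C(C)(C)O1; water O
Why: Iridium-catalysed C–H borylation is sterically controlled and takes the only C–H without an ortho substituent (C5, para to prenyl); periodate then cleaves the pinacol to free the boronic acid.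

Step 19
Reactants: 13 chalcone-diene tetraacetate; 17 diacetoxyphenyl α'-hydroxy enone (1.5 equiv)
Product: 26 1-[(1R,2S,6S)-2-{2,6-diacetoxy-3-[(E)-3-(2,4-diacetoxyphenyl)prop-2-enoyl]phenyl}-6-(2,4-diacetoxyphenyl)-4-methylcyclohex-3-en-1-yl]-2-hydroxy-2-methylpropan-1-one
Conditions: [Cu((R,R)-tBu-box)](SbF6)2 (15 mol %; tBu-box = 2,2'-(propane-2,2-diyl)bis(4-tert-butyl-4,5-dihydrooxazole)), 4 Å molecular sieves, CH2Cl2, 0 °C → rt
Reagents that add atoms: none
Why: Catalytic enantioselective Diels–Alder reaction in which the hydroxy enone binds copper as an s-cis five-membered chelate, the (R,R)-ligand blocks the α-Re face, and the diene adds endo to the Si face with its CH2 terminus on the β-carbon, setting C1 (R), C2 (S) and C6 (S) together (acyl cis to the C2 aryl, trans to the C6 aryl).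

Step 20
Reactants: 26 Diels–Alder ketol
Product: 27 (1R,2S,6S)-2-{2,6-diacetoxy-3-[(E)-3-(2,4-diacetoxyphenyl)prop-2-enoyl]phenyl}-6-(2,4-diacetoxyphenyl)-4-methylcyclohex-3-ene-1-carboxylic acid
Conditions: NaIO4, MeOH/H2O (2:1), rt
Reagents that add atoms: water O (hydroxyl oxygen of the acid; NaIO4 is the oxidant)
Why: Periodate cleavage of the α-hydroxy ketone (Malaprade-type) releases acetone and unmasks the acid under near-neutral conditions that leave C1 and the acetates alone.

Step 21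
Reactants: 27 cyclohexenecarboxylic acid
Product: 28 S-phenyl (1R,2S,6S)-2-{2,6-diacetoxy-3-[(E)-3-(2,4-diacetoxyphenyl)prop-2-enoyl]phenyl}-6-(2,4-diacetoxyphenyl)-4-methylcyclohex-3-ene-1-carbothioate
Conditions: PhSH (1.1 equiv), DCC, HOBt, EtOAc, 0 °C → rt
Reagents that add atoms: thiophenol Sc1ccccc1
Why: Carbodiimide (Steglich-type) thioesterification through the HOBt active ester needs no added base, so C1 does not epimerise and the aryl acetates are not thiolysed.

Step 22
Reactants: 28 S-phenyl thioester; 25 arylboronic acid (1.5 equiv)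
Product: 29 (E)-1-{2,4-diacetoxy-3-[(1S,5S,6R)-6-[3,5-diacetoxy-4-(3-methylbut-2-en-1-yl)benzoyl]-5-(2,4-diacetoxyphenyl)-3-methylcyclohex-2-en-1-yl]phenyl}-3-(2,4-diacetoxyphenyl)prop-2-en-1-one (octaacetate)
Conditions: Pd2(dba)3 (5 mol %), P(OEt)3 (20 mol %), Cu(O2CC4H3S) (copper thiophene-2-carboxylate, 1.6 equiv), THF, rt → 45 °C
Reagents that add atoms: none
Why: Liebeskind–Srogl coupling, in which zerovalent palladium inserts into the C–S bond and the copper carboxylate takes up thiolate and activates boron without base, so acetates, enone and the C1 stereocentre are untouched.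

Step 23
Reactants: 29 octaacetate
Product: 30 kuwanon J as drawn, (E)-1-{3-[(1S,5S,6R)-6-[3,5-dihydroxy-4-(3-methylbut-2-en-1-yl)benzoyl]-5-(2,4-dihydroxyphenyl)-3-methylcyclohex-2-en-1-yl]-2,4-dihydroxyphenyl}-3-(2,4-dihydroxyphenyl)prop-2-en-1-one
Conditions: K2CO3 (cat.), MeOH, 0 °C → rt, Ar; AcOH quench
Reagents that add atoms: none
Why: Base-catalysed transesterification (Zemplén-type methanolysis) removes all eight aryl acetates without acid, so the prenyl group, the ketone and the three stereocentres are preserved.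

## Compound list

1 | resorcinol | Oc1cccc(O)c1 | starting material
2 | [(2,4-dihydroxyphenyl)methylidene]dimethylammonium chloride | C[N+](C)=Cc1ccc(O)cc1O.[Cl-] | intermediate
3 | 2,4-dihydroxybenzaldehyde | O=Cc1ccc(O)cc1O | intermediate
4 | 2,4-bis(methoxymethoxy)benzaldehyde | COCOc1ccc(C=O)c(OCOC)c1 | intermediate
5 | 1-(2,4-dihydroxyphenyl)ethanone | CC(=O)c1ccc(O)cc1O | intermediate
6 | 1-(2,4-dihydroxy-3-iodophenyl)ethanone | CC(=O)c1ccc(O)c(I)c1O | intermediate
7 | 1-[2-hydroxy-3-iodo-4-(methoxymethoxy)phenyl]ethanone | COCOc1ccc(C(C)=O)c(O)c1I | intermediate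
8 | (E)-1-[2-hydroxy-3-iodo-4-(methoxymethoxy)phenyl]-3-[2,4-bis(methoxymethoxy)phenyl]prop-2-en-1-one | COCOc1ccc(/C=C/C(=O)c2ccc(OCOC)c(I)c2O)c(OCOC)c1 | intermediate
9 | (E)-1-(2,4-dihydroxy-3-iodophenyl)-3-(2,4-dihydroxyphenyl)prop-2-en-1-one | O=C(/C=C/c1ccc(O)cc1O)c1ccc(O)c(I)c1O | intermediate
10 | (E)-1-(2,4-diacetoxy-3-iodophenyl)-3-(2,4-diacetoxyphenyl)prop-2-en-1-one | CC(=O)Oc1ccc(/C=C/C(=O)c2ccc(OC(C)=O)c(I)c2OC(C)=O)c(OC(C)=O)c1 | intermediate
11 | 2-methylbut-1-en-3-yne | C=C(C)C#C | starting material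
12 | (E)-tributyl(3-methylbuta-1,3-dien-1-yl)stannane | CCCC[Sn](CCCC)(CCCC)/C=C/C(C)=C | intermediate
13 | (E)-1-{2,4-diacetoxy-3-[(E)-3-methylbuta-1,3-dien-1-yl]phenyl}-3-(2,4-diacetoxyphenyl)prop-2-en-1-one | CC(=O)Oc1ccc(/C=C/C(=O)c2ccc(OC(C)=O)c(/C=C/C(C)=C)c2OC(C)=O)c(OC(C)=O)c1 | intermediate
14 | 3-hydroxy-3-methylbutan-2-one | CC(=O)C(C)(C)O | starting material
15 | (E)-1-[2,4-bis(methoxymethoxy)phenyl]-4-hydroxy-4-methylpent-1-en-3-one | COCOc1ccc(/C=C/C(=O)C(C)(C)O)c(OCOC)c1 | intermediate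
16 | (E)-1-(2,4-dihydroxyphenyl)-4-hydroxy-4-methylpent-1-en-3-one | CC(C)(O)C(=O)/C=C/c1ccc(O)cc1O | intermediate
17 | (E)-1-(2,4-diacetoxyphenyl)-4-hydroxy-4-methylpent-1-en-3-one | CC(=O)Oc1ccc(/C=C/C(=O)C(C)(C)O)c(OC(C)=O)c1 | intermediate
18 | 1,3-bis(methoxymethoxy)benzene | COCOc1cccc(OCOC)c1 | intermediate
19 | 1-bromo-3-methylbut-2-ene | CC(C)=CCBr | starting material
20 | [2,6-bis(methoxymethoxy)phenyl]lithium | [Li]c1c(OCOC)cccc1OCOC | intermediate
21 | 1,3-bis(methoxymethoxy)-2-(3-methylbut-2-en-1-yl)benzene | COCOc1cccc(OCOC)c1CC=C(C)C | intermediate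
22 | 2-(3-methylbut-2-en-1-yl)benzene-1,3-diol | CC(C)=CCc1c(O)cccc1O | intermediate
23 | 2-(3-methylbut-2-en-1-yl)-1,3-phenylene diacetate | CC(=O)Oc1cccc(OC(C)=O)c1CC=C(C)C | intermediate
24 | 2-(3-methylbut-2-en-1-yl)-5-(4,4,5,5-tetramethyl-1,3,2-dioxaborolan-2-yl)-1,3-phenylene diacetate | CC(=O)Oc1cc(B2OC(C)(C)C(C)(C)O2)cc(OC(C)=O)c1CC=C(C)C | intermediate
25 | [3,5-diacetoxy-4-(3-methylbut-2-en-1-yl)phenyl]boronic acid | CC(=O)Oc1cc(B(O)O)cc(OC(C)=O)c1CC=C(C)C | intermediate
26 | 1-[(1R,2S,6S)-2-{2,6-diacetoxy-3-[(E)-3-(2,4-diacetoxyphenyl)prop-2-enoyl]phenyl}-6-(2,4-diacetoxyphenyl)-4-methylcyclohex-3-en-1-yl]-2-hydroxy-2-methylpropan-1-one | CC(C)(O)C(=O)[C@H]1[C@@H](c2c(OC(C)=O)ccc(C(=O)/C=C/c3ccc(OC(C)=O)cc3OC(C)=O)c2OC(C)=O)C=C(C)C[C@@H]1c1ccc(OC(C)=O)cc1OC(C)=O | intermediate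
27 | (1R,2S,6S)-2-{2,6-diacetoxy-3-[(E)-3-(2,4-diacetoxyphenyl)prop-2-enoyl]phenyl}-6-(2,4-diacetoxyphenyl)-4-methylcyclohex-3-ene-1-carboxylic acid | OC(=O)[C@H]1[C@@H](c2c(OC(C)=O)ccc(C(=O)/C=C/c3ccc(OC(C)=O)cc3OC(C)=O)c2OC(C)=O)C=C(C)C[C@@H]1c1ccc(OC(C)=O)cc1OC(C)=O | intermediate
28 | S-phenyl (1R,2S,6S)-2-{2,6-diacetoxy-3-[(E)-3-(2,4-diacetoxyphenyl)prop-2-enoyl]phenyl}-6-(2,4-diacetoxyphenyl)-4-methylcyclohex-3-ene-1-carbothioate | O=C(Sc1ccccc1)[C@H]1[C@@H](c2c(OC(C)=O)ccc(C(=O)/C=C/c3ccc(OC(C)=O)cc3OC(C)=O)c2OC(C)=O)C=C(C)C[C@@H]1c1ccc(OC(C)=O)cc1OC(C)=O | intermediate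
29 | octaacetate of the target | CC(C)=CCc1c(OC(C)=O)cc(C(=O)[C@H]2[C@@H](c3c(OC(C)=O)ccc(C(=O)/C=C/c4ccc(OC(C)=O)cc4OC(C)=O)c3OC(C)=O)C=C(C)C[C@@H]2c2ccc(OC(C)=O)cc2OC(C)=O)cc1OC(C)=O | intermediate
30 | kuwanon J as drawn | CC(C)=CCc1c(O)cc(C(=O)[C@H]2[C@@H](c3c(O)ccc(C(=O)/C=C/c4ccc(O)cc4O)c3O)C=C(C)C[C@@H]2c2ccc(O)cc2O)cc1O | target

## Step count and risks

Total step count: 23. Longest linear sequence: 12 steps (3, 4, 5, 6, 7, 8, 10, 19, 20, 21, 22, 23).

**Step 19 (Diels–Alder).** A β-aryl hydroxy enone with an acyclic aryl diene is at the edge of the demonstrated scope of this catalyst; turnover may be slow, or the exo isomer may form. The fallback replaces copper chelation by iminium catalysis. It sets out from 2,4-dihydroxybenzaldehyde 3, which is acetylated (Ac2O, pyridine) to 2,4-diacetoxybenzaldehyde F1. Homologation with Ph3P=CHCHO (toluene, 80 °C) gives (E)-3-(2,4-diacetoxyphenyl)prop-2-enal F2. F2 and diene 13 are combined under (2S,5S)-5-benzyl-2-tert-butyl-3-methylimidazolidin-4-one trifluoroacetate (second-generation MacMillan imidazolidinone, 20 mol %, MeCN/H2O, 0 °C → rt). The benzyl group shields the Re face of the E-iminium ion, so the diene again adds endo to the Si face and gives (1R,2S,6S)-cyclohexenecarbaldehyde F3. Pinnick oxidation (NaClO2, NaH2PO4, 2-methylbut-2-ene, tBuOH/H2O) comes back to the route at acid 27.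

**Step 22 (acyl coupling).** The thioester is flanked by two aryl-bearing carbons, so insertion and transmetalation may be slow. The fallback sets out from acid 27 and skips the thioester. Ghosez's reagent (1-chloro-N,N,2-trimethylprop-1-en-1-amine, CH2Cl2, 0 °C) gives the acid chloride F4 under neutral conditions. F4 is coupled with boronic acid 25 without base (Pd(PPh3)4 5 mol %, copper thiophene-2-carboxylate 1.5 equiv, Et2O/THF, rt) and comes back at octaacetate 29.

**Step 18 (C–H borylation).** The prenyl alkene may be hydroborated or borylated by the iridium boryl species. The fallback borylates before any alkene is present. It sets out from resorcinol 1, iodinated (I2, NaHCO3, H2O, 0 °C) to 2-iodobenzene-1,3-diol F5 and acetylated (Ac2O, pyridine) to 2-iodo-1,3-phenylene diacetate F6. Borylation under the same iridium conditions gives 2-iodo-5-(pinacolboryl)-1,3-phenylene diacetate F7. Base-free Stille coupling (Pd(PPh3)4, DMF, 80 °C) with tributyl(3-methylbut-2-en-1-yl)stannane F8, made from prenyl bromide 19 and Bu3SnLi in THF, installs the prenyl group and leaves the boronate untouched. The fallback comes back at pinacol boronate 24, which then goes through the periodate stage of step 18 to 25.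

## Further compounds

F1 | step 19 | 2,4-diacetoxybenzaldehyde | CC(=O)Oc1ccc(C=O)c(OC(C)=O)c1
F2 | step 19 | (E)-3-(2,4-diacetoxyphenyl)prop-2-enal | CC(=O)Oc1ccc(/C=C/C=O)c(OC(C)=O)c1
F3 | step 19 | (1R,2S,6S)-2-{2,6-diacetoxy-3-[(E)-3-(2,4-diacetoxyphenyl)prop-2-enoyl]phenyl}-6-(2,4-diacetoxyphenyl)-4-methylcyclohex-3-ene-1-carbaldehyde | O=C[C@H]1[C@@H](c2c(OC(C)=O)ccc(C(=O)/C=C/c3ccc(OC(C)=O)cc3OC(C)=O)c2OC(C)=O)C=C(C)C[C@@H]1c1ccc(OC(C)=O)cc1OC(C)=O
F4 | step 22 | (1R,2S,6S)-2-{2,6-diacetoxy-3-[(E)-3-(2,4-diacetoxyphenyl)prop-2-enoyl]phenyl}-6-(2,4-diacetoxyphenyl)-4-methylcyclohex-3-ene-1-carbonyl chloride | ClC(=O)[C@H]1[C@@H](c2c(OC(C)=O)ccc(C(=O)/C=C/c3ccc(OC(C)=O)cc3OC(C)=O)c2OC(C)=O)C=C(C)C[C@@H]1c1ccc(OC(C)=O)cc1OC(C)=O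
F5 | step 18 | 2-iodobenzene-1,3-diol | Oc1cccc(O)c1I
F6 | step 18 | 2-iodo-1,3-phenylene diacetate | CC(=O)Oc1cccc(OC(C)=O)c1I
F7 | step 18 | 2-iodo-5-(4,4,5,5-tetramethyl-1,3,2-dioxaborolan-2-yl)-1,3-phenylene diacetate | CC(=O)Oc1cc(B2OC(C)(C)C(C)(C)O2)cc(OC(C)=O)c1I
F8 | step 18 | tributyl(3-methylbut-2-en-1-yl)stannane | CCCC[Sn](CCCC)(CCCC)CC=C(C)C
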